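**Retrosynthetic overview**
1. The last bond is C11'=C12' (Wittig): hydroxy-trienal 25 (ring A, butenolide and the C10 unit) plus C15 phosphonium salt 34, whose β-ring is bought as (4R,6R)-actinol 26 and extended by Stille coupling.
2. The (Z)-ylidene bond C11=C12 comes from a vinylogous Mukaiyama aldol/elimination of butenolide 20 with trienedial 21; C8–C9 comes from a B-alkyl Suzuki coupling of vinylcyclohexenol 17 with 3-bromofuranone 18.
3. Enabling feature: in ring A (carotenoid numbering C1–C6, side chain from C7) the oxygen on C3 and carbon C7 on C6 stand 1,4 across the C4=C5 double bond, and C1(CH3)2–C2H2 is an isobutylene unit. With C7 at the carboxyl level, ring A is the Diels–Alder adduct of a 4-methyl-2-pyrone (ring O and C=O become O–C3 and C7) with isobutylene.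
4. Key step: enantioselective inverse-demand [4+2] of the flat pyrone ester 6 with isobutylene gives bicyclic lactone 8. The activating bridgehead ester is then removed (deallylation, Barton decarboxylation), the lactone bridge is cut (i-Bu2AlH, Wittig) and C3 is inverted (Mitsunobu).
5. Ring order: 2-pyrone (step 3, temporary), then the ring A carbocycle (step 4); the butenolide (18) and the β-ring (26) are brought in ready-made.

Key step: step 4

Remark: the (S,S)-ligand in step 4 (2,2'-(propane-2,2-diyl)bis[(4S)-4-tert-butyl-4,5-dihydro-1,3-oxazole]) is assigned by analogy with the square-planar copper–bis(oxazoline)–1,3-dicarbonyl model; should the sense of induction be opposite, the (R,R)-ligand is used and nothing else changes.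
Remark: compounds 1, 2, 7, 18, 21, 26 and 30 are taken as catalogue chemicals.

**Route**

Step 1
Reactants: 1 diallyl malonate; 2 acetone
Product: 3 bis(prop-2-en-1-yl) 2-(propan-2-ylidene)propanedioate
Conditions: Ac2O, ZnCl2 (cat.), reflux
Reagents that add atoms: none
Why: Knoevenagel condensation of a malonate with acetone, with acetic anhydride taking up the water under ZnCl2 catalysis; no stereocentre is formed.

Step 2
Reactants: 3 bis(prop-2-en-1-yl) 2-(propan-2-ylidene)propanedioate
Product: 4 bis(prop-2-en-1-yl) 2-[(3E)-4-(dimethylamino)but-3-en-2-ylidene]propanedioate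
Conditions: Me2NCH(OMe)2 (1.1 equiv), DMF, 100 °C, MeOH distilled off
Reagents that add atoms: N,N-dimethylformamide dimethyl acetal, COC(OC)N(C)C
Why: The γ-methyl groups of an alkylidene malonate are vinylogously acidic and condense with the formamide acetal (vinylogous aminomethylenation) to the push–pull (E)-dienamine; no stereocentre is formed.

Step 3
Reactants: 4 bis(prop-2-en-1-yl) 2-[(3E)-4-(dimethylamino)but-3-en-2-ylidene]propanedioate
Product: 6 prop-2-en-1-yl 4-methyl-2-oxo-2H-pyran-3-carboxylate, via aldehyde 5 (not isolated)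
Conditions: HCO2H (88% aq.), 90 °C
Reagents that add atoms: water, O
Why: Acid hydrolysis of the enamine gives aldehyde 5, whose enol oxygen lactonises onto the cis ester with loss of allyl alcohol, the standard 2-pyrone-3-carboxylate synthesis from 3-heteroatom-substituted allylidene malonates; no stereocentre is formed.

Step 4
Reactants: 6 prop-2-en-1-yl 4-methyl-2-oxo-2H-pyran-3-carboxylate; 7 2-methylpropene (isobutylene)
Product: 8 prop-2-en-1-yl (1S,4R)-5,8,8-trimethyl-3-oxo-2-oxabicyclo[2.2.2]oct-5-ene-4-carboxylate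
Conditions: [Cu((S,S)-t-Bu-box)](SbF6)2 (10 mol %), 4 Å MS, CH2Cl2, 7 (10 equiv), sealed tube, −20 °C → rt
Reagents that add atoms: none
Why: Proposed new method: the cationic divalent-copper bis(oxazoline) complex chelates the lactone and ester carbonyl groups of 6 and lowers the LUMO of the pyrone diene, so that isobutylene should add in an inverse-electron-demand, strongly asynchronous [4+2] cycloaddition in which its CH2 terminus bonds to pyrone C6 (the future carbinol carbon) while the developing tertiary cationic carbon closes onto pyrone C3 (the future ring carbon that carries the side chain). The closest known reaction type is the chiral-Lewis-acid-catalysed inverse-demand Diels–Alder reaction of 3-alkoxycarbonyl-2-pyrones with enol ethers, vinyl sulfides and styrene-type alkenes, extended here to a 1,1-dialkylethylene of comparable π-nucleophilicity. The one ring that is closed, the cyclohexene of ring A, is closed by this intermolecular [4+2] event with both σ-bonds formed suprafacially on one face of the flat pyrone, whose ring O–C(=O) unit is thereby lifted into the lactone bridge of a 2-oxabicyclo[2.2.2]octenone. The two new stereocentres are the bridgeheads: their cis relationship is enforced by the bridge, no endo/exo question arises because each alkene carbon carries two identical substituents, and the absolute configuration is set by the twofold-symmetric ligand, which leaves one face of the chelated pyrone open. The step needs regioselectivity, which the polarity of the 3-acyl-2-pyrone (C6 electrophilic, C3 enolate-like) against the Markovnikov polarity of isobutylene secures, and it needs ring closure to outrun ene-type proton loss and alkene oligomerisation, for which the mild chelating Lewis acid, molecular sieves and low temperature are chosen, the low temperature also keeping the adduct from losing CO2.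

Step 5
Reactants: 8 prop-2-en-1-yl (1S,4R)-5,8,8-trimethyl-3-oxo-2-oxabicyclo[2.2.2]oct-5-ene-4-carboxylate
Product: 9 (1S,4R)-5,8,8-trimethyl-3-oxo-2-oxabicyclo[2.2.2]oct-5-ene-4-carboxylic acid
Conditions: Pd(PPh3)4 (3 mol %), HCO2H, Et3N, THF, rt
Reagents that add atoms: none
Why: Tsuji–Trost deallylation with formate as hydride donor: zerovalent palladium ionises the unhindered allyl ester much faster than the hindered bridgehead allylic lactone, and the bridgehead acid cannot decarboxylate through an enol (anti-Bredt), so both stereocentres are untouched.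

Step 6
Reactants: 9 (1S,4R)-5,8,8-trimethyl-3-oxo-2-oxabicyclo[2.2.2]oct-5-ene-4-carboxylic acid
Product: 12 (1S,4R)-5,8,8-trimethyl-2-oxabicyclo[2.2.2]oct-5-en-3-one, via acid chloride 10 (not isolated), via Barton ester 11 (not isolated)
Conditions: (COCl)2, DMF (cat.), CH2Cl2, 0 °C → rt; then N-hydroxypyridine-2-thione sodium salt, DMAP (cat.), t-BuSH, THF, hν (tungsten lamp), 20–30 °C
Reagents that add atoms: none
Why: Barton reductive decarboxylation: the thiohydroxamate ester fragments under light to the bridgehead radical, which takes hydrogen from the thiol, and because a bridgehead cannot invert the configuration of the carbon that becomes C6 is retained by geometry.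

Step 7
Reactants: 12 (1S,4R)-5,8,8-trimethyl-2-oxabicyclo[2.2.2]oct-5-en-3-one
Product: 13 (1S,4R)-5,8,8-trimethyl-2-oxabicyclo[2.2.2]oct-5-en-3-ol (lactol; anomer mixture)
Conditions: i-Bu2AlH (1.1 equiv), CH2Cl2, −78 °C; aq. potassium sodium tartrate
Reagents that add atoms: none
Why: Partial reduction of a lactone to the lactol with i-Bu2AlH, the tetrahedral aluminate being stable at −78 °C; the anomeric centre is inconsequential and the crude lactol is used at once.

Step 8
Reactants: 13 (1S,4R)-5,8,8-trimethyl-2-oxabicyclo[2.2.2]oct-5-en-3-ol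
Product: 15 (1S,4R)-4-ethenyl-3,5,5-trimethylcyclohex-2-en-1-ol, via hydroxy-aldehyde 14 (not isolated)
Conditions: Ph3PCH3Br (3 equiv), KOt-Bu (2.9 equiv), THF, −20 °C → rt
Reagents that add atoms: methyltriphenylphosphonium bromide, C[P+](c1ccccc1)(c1ccccc1)c1ccccc1.[Br-]
Why: Wittig methylenation of the lactol through its open hydroxy-aldehyde tautomer 14, run cold with excess ylide so that olefination outruns epimerisation or conjugation at the α-carbon (C6); the cis relationship of hydroxyl and vinyl group is inherited from the bridge.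

Step 9
Reactants: 15 (1S,4R)-4-ethenyl-3,5,5-trimethylcyclohex-2-en-1-ol
Product: 16 (1R,4R)-4-ethenyl-3,5,5-trimethylcyclohex-2-en-1-yl 4-nitrobenzoate
Conditions: 4-nitrobenzoic acid, PPh3, DIAD, THF, 0 °C → rt
Reagents that add atoms: 4-nitrobenzoic acid, O=C(O)c1ccc(cc1)[N+](=O)[O-]
Why: Mitsunobu reaction: SN2 displacement of the allylic oxyphosphonium by the carboxylate, which enters on the face away from the vinyl group, inverts the carbinol centre (C3) from S to R and so gives the trans relationship that the target needs.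

Step 10
Reactants: 16 (1R,4R)-4-ethenyl-3,5,5-trimethylcyclohex-2-en-1-yl 4-nitrobenzoate
Product: 17 (1R,4R)-4-ethenyl-3,5,5-trimethylcyclohex-2-en-1-ol
Conditions: K2CO3 (cat.), MeOH, rt
Reagents that add atoms: none
Why: Transesterification of the activated aryl ester with methanol under carbonate catalysis cleaves the acyl–oxygen bond only, so the configuration at the carbinol carbon is kept.

Step 11
Reactants: 17 (1R,4R)-4-ethenyl-3,5,5-trimethylcyclohex-2-en-1-ol; 18 3-bromofuran-2(5H)-one
Product: 20 3-{2-[(1R,4R)-4-hydroxy-2,6,6-trimethylcyclohex-2-en-1-yl]ethyl}furan-2(5H)-one, via alkylborane 19 (not isolated)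
Conditions: 9-BBN (2.5 equiv, allowing for the free hydroxyl), THF, 0 °C → rt; then 18, PdCl2(dppf) (5 mol %), AsPh3 (5 mol %), aq. K3PO4, DMF, rt
Reagents that add atoms: none
Why: 9-BBN hydroborates only the terminal vinyl group (anti-Markovnikov, the trisubstituted ring alkene being inert) and the B-alkyl Suzuki–Miyaura coupling with the α-bromobutenolide forms the C8–C9 bond without touching a stereocentre.

Step 12
Reactants: 20 3-{2-[(1R,4R)-4-hydroxy-2,6,6-trimethylcyclohex-2-en-1-yl]ethyl}furan-2(5H)-one; 21 (2E,4E,6E)-2,7-dimethylocta-2,4,6-trienedial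
Product: 24 (2E,4E,6E,8Z)-8-[4-(2-{(1R,4R)-4-[(tert-butyldimethylsilyl)oxy]-2,6,6-trimethylcyclohex-2-en-1-yl}ethyl)-5-oxofuran-2(5H)-ylidene]-2,7-dimethylocta-2,4,6-trienal, via bis-silyl furan 22 (not isolated), via aldol silyl ether 23 (not isolated)
Conditions: TBSOTf (2.4 equiv), i-Pr2NEt (4 equiv), CH2Cl2, 0 °C; 21 (3 equiv), −78 → −20 °C; then DBU (3 equiv), rt
Reagents that add atoms: tert-butyldimethylsilyl trifluoromethanesulfonate, CC(C)(C)[Si](C)(C)OS(=O)(=O)C(F)(F)F
Why: Vinylogous Mukaiyama aldol of the 2-silyloxyfuran formed in the flask (the free hydroxyl is silylated in the same pot) at its C5 with one aldehyde group of the excess dialdehyde, then E1cB elimination of silanolate with DBU, in which both diastereomers of 23 should converge on the thermodynamically preferred (Z)-ylidene butenolide.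

Step 13
Reactants: 24 (2E,4E,6E,8Z)-8-[4-(2-{(1R,4R)-4-[(tert-butyldimethylsilyl)oxy]-2,6,6-trimethylcyclohex-2-en-1-yl}ethyl)-5-oxofuran-2(5H)-ylidene]-2,7-dimethylocta-2,4,6-trienal
Product: 25 (2E,4E,6E,8Z)-8-(4-{2-[(1R,4R)-4-hydroxy-2,6,6-trimethylcyclohex-2-en-1-yl]ethyl}-5-oxofuran-2(5H)-ylidene)-2,7-dimethylocta-2,4,6-trienal
Conditions: HF·pyridine, pyridine, THF, 0 °C → rt
Reagents that add atoms: none
Why: Fluoride-driven cleavage of the silyl ether under pyridine-buffered conditions, which should leave the lactone, the aldehyde and the acid-sensitive allylic alcohol intact; no stereocentre is touched.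

Step 14
Reactants: 26 (4R,6R)-4-hydroxy-2,2,6-trimethylcyclohexan-1-one (actinol)
Product: 27 (4R,6R)-2,2,6-trimethyl-4-[(triethylsilyl)oxy]cyclohexan-1-one
Conditions: Et3SiCl, imidazole, DMF, 0 °C → rt
Reagents that add atoms: chlorotriethylsilane, CC[Si](Cl)(CC)CC
Why: Standard silylation of a secondary alcohol; the labile triethylsilyl group is chosen so that it falls off by itself in step 18.

Step 15
Reactants: 27 (4R,6R)-2,2,6-trimethyl-4-[(triethylsilyl)oxy]cyclohexan-1-one
Product: 29 (4R)-2,6,6-trimethyl-4-[(triethylsilyl)oxy]cyclohex-1-en-1-yl trifluoromethanesulfonate, via lithium enolate 28 (not isolated)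
Conditions: LiN(i-Pr)2, THF, −78 °C; PhNTf2, −78 °C → rt
Reagents that add atoms: N-phenylbis(trifluoromethanesulfonimide), O=S(=O)(N(c1ccccc1)S(=O)(=O)C(F)(F)F)C(F)(F)F
Why: The ketone can enolise only toward the methyl-bearing carbon (the other α-carbon is quaternary), so a single tetrasubstituted enolate forms and is trapped on oxygen as the enol triflate; the methyl-bearing stereocentre is erased as planned and the silyloxy centre is untouched.

Step 16
Reactants: 30 (2E)-3-methylpent-2-en-4-yn-1-ol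
Product: 31 (2E,4E)-3-methyl-5-(tributylstannyl)penta-2,4-dien-1-ol
Conditions: Bu3SnH, PdCl2(PPh3)2 (2 mol %), THF, 0 °C
Reagents that add atoms: tributyltin hydride, CCCC[SnH](CCCC)CCCC
Why: Palladium-catalysed syn-hydrostannylation of the terminal alkyne of a conjugated enyne places tin on the terminal carbon and gives the (E)-alkenylstannane.

Step 17
Reactants: 29 (4R)-2,6,6-trimethyl-4-[(triethylsilyl)oxy]cyclohex-1-en-1-yl trifluoromethanesulfonate; 31 (2E,4E)-3-methyl-5-(tributylstannyl)penta-2,4-dien-1-ol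
Product: 32 (2E,4E)-3-methyl-5-{(4R)-2,6,6-trimethyl-4-[(triethylsilyl)oxy]cyclohex-1-en-1-yl}penta-2,4-dien-1-ol
Conditions: Pd2(dba)3 (2.5 mol %), AsPh3 (20 mol %), NMP, 50 °C
Reagents that add atoms: none
Why: Stille coupling of the hindered cyclohexenyl triflate with the dienylstannane, with AsPh3 speeding up transmetalation, forms the C6'–C7' bond with retention of both alkene geometries.

Step 18
Reactants: 32 (2E,4E)-3-methyl-5-{(4R)-2,6,6-trimethyl-4-[(triethylsilyl)oxy]cyclohex-1-en-1-yl}penta-2,4-dien-1-ol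
Product: 34 {(2E,4E)-5-[(4R)-4-hydroxy-2,6,6-trimethylcyclohex-1-en-1-yl]-3-methylpenta-2,4-dien-1-yl}triphenylphosphonium bromide, via diol 33 (not isolated)
Conditions: Ph3P·HBr (1.2 equiv), MeOH, 0 °C → rt
Reagents that add atoms: triphenylphosphine hydrobromide, [Br-].c1ccc(cc1)[PH+](c1ccccc1)c1ccccc1
Why: The acidic phosphonium salt first methanolyses the triethylsilyl ether and then converts the allylic alcohol through its allyl cation into the allylic phosphonium salt (the standard preparation of carotenoid Wittig salts), the chain settling in the more stable (E,E) form.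

Step 19
Reactants: 25 (2E,4E,6E,8Z)-8-(4-{2-[(1R,4R)-4-hydroxy-2,6,6-trimethylcyclohex-2-en-1-yl]ethyl}-5-oxofuran-2(5H)-ylidene)-2,7-dimethylocta-2,4,6-trienal; 34 {(2E,4E)-5-[(4R)-4-hydroxy-2,6,6-trimethylcyclohex-1-en-1-yl]-3-methylpenta-2,4-dien-1-yl}triphenylphosphonium bromide
Product: 37 target CNP0242041.1, via ylide 35 (not isolated), via 11'Z isomer 36 (not isolated)
Conditions: NaOMe, CH2Cl2–MeOH, 0 °C → rt; then heptane, 80 °C, dark, argon
Reagents that add atoms: none
Why: Wittig olefination forms C11'=C12', and the sterically hindered 11'Z isomer 36 that the semi-stabilised ylide gives alongside the E product should isomerise thermally to the all-E chain, while the (Z)-ylidene butenolide, the thermodynamic isomer, stays and no stereocentre is touched.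

**Compound list**
1 | diallyl malonate (bis(prop-2-en-1-yl) propanedioate) | C=CCOC(=O)CC(=O)OCC=C | starting material
2 | acetone | CC(C)=O | starting material
3 | bis(prop-2-en-1-yl) 2-(propan-2-ylidene)propanedioate | CC(C)=C(C(=O)OCC=C)C(=O)OCC=C | intermediate
4 | bis(prop-2-en-1-yl) 2-[(3E)-4-(dimethylamino)but-3-en-2-ylidene]propanedioate | CN(C)/C=C/C(C)=C(C(=O)OCC=C)C(=O)OCC=C | intermediate
5 | bis(prop-2-en-1-yl) 2-(4-oxobutan-2-ylidene)propanedioate | O=CCC(C)=C(C(=O)OCC=C)C(=O)OCC=C | intermediate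
6 | prop-2-en-1-yl 4-methyl-2-oxo-2H-pyran-3-carboxylate | CC1=C(C(=O)OCC=C)C(=O)OC=C1 | intermediate
7 | 2-methylpropene (isobutylene) | CC(C)=C | starting material
8 | prop-2-en-1-yl (1S,4R)-5,8,8-trimethyl-3-oxo-2-oxabicyclo[2.2.2]oct-5-ene-4-carboxylate | CC1=C[C@@H]2CC(C)(C)[C@@]1(C(=O)OCC=C)C(=O)O2 | intermediate
9 | (1S,4R)-5,8,8-trimethyl-3-oxo-2-oxabicyclo[2.2.2]oct-5-ene-4-carboxylic acid | CC1=C[C@@H]2CC(C)(C)[C@@]1(C(=O)O)C(=O)O2 | intermediate
10 | (1S,4S)-5,8,8-trimethyl-3-oxo-2-oxabicyclo[2.2.2]oct-5-ene-4-carbonyl chloride (same spatial arrangement as 9; the descriptor changes by priority only) | CC1=C[C@@H]2CC(C)(C)[C@@]1(C(Cl)=O)C(=O)O2 | intermediate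
11 | 2-thioxopyridin-1(2H)-yl (1S,4S)-5,8,8-trimethyl-3-oxo-2-oxabicyclo[2.2.2]oct-5-ene-4-carboxylate (Barton ester; same spatial arrangement as 9) | CC1=C[C@@H]2CC(C)(C)[C@@]1(C(=O)On1ccccc1=S)C(=O)O2 | intermediate
12 | (1S,4R)-5,8,8-trimethyl-2-oxabicyclo[2.2.2]oct-5-en-3-one | CC1=C[C@@H]2CC(C)(C)[C@H]1C(=O)O2 | intermediate
13 | (1S,4R)-5,8,8-trimethyl-2-oxabicyclo[2.2.2]oct-5-en-3-ol (lactol, both anomers) | CC1=C[C@@H]2CC(C)(C)[C@H]1C(O)O2 | intermediate
14 | (1R,4S)-4-hydroxy-2,6,6-trimethylcyclohex-2-ene-1-carbaldehyde | CC1=C[C@@H](O)CC(C)(C)[C@H]1C=O | intermediate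
15 | (1S,4R)-4-ethenyl-3,5,5-trimethylcyclohex-2-en-1-ol (hydroxyl and vinyl cis) | CC1=C[C@@H](O)CC(C)(C)[C@H]1C=C | intermediate
16 | (1R,4R)-4-ethenyl-3,5,5-trimethylcyclohex-2-en-1-yl 4-nitrobenzoate | CC1=C[C@H](OC(=O)c2ccc(cc2)[N+](=O)[O-])CC(C)(C)[C@H]1C=C | intermediate
17 | (1R,4R)-4-ethenyl-3,5,5-trimethylcyclohex-2-en-1-ol (hydroxyl and vinyl trans) | CC1=C[C@H](O)CC(C)(C)[C@H]1C=C | intermediate
18 | 3-bromofuran-2(5H)-one | O=C1OCC=C1Br | starting material
19 | 9-{2-[(1R,4R)-4-hydroxy-2,6,6-trimethylcyclohex-2-en-1-yl]ethyl}-9-borabicyclo[3.3.1]nonane | CC1=C[C@H](O)CC(C)(C)[C@H]1CCB1C2CCCC1CCC2 | intermediate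
20 | 3-{2-[(1R,4R)-4-hydroxy-2,6,6-trimethylcyclohex-2-en-1-yl]ethyl}furan-2(5H)-one | CC1=C[C@H](O)CC(C)(C)[C@H]1CCC1=CCOC1=O | intermediate
21 | (2E,4E,6E)-2,7-dimethylocta-2,4,6-trienedial | O=C/C(C)=C/C=C/C=C(C)/C=O | starting material
22 | tert-butyl{[3-(2-{(1R,4R)-4-[(tert-butyldimethylsilyl)oxy]-2,6,6-trimethylcyclohex-2-en-1-yl}ethyl)furan-2-yl]oxy}dimethylsilane | CC1=C[C@H](O[Si](C)(C)C(C)(C)C)CC(C)(C)[C@H]1CCc1ccoc1O[Si](C)(C)C(C)(C)C | intermediate
23 | 5-{(2E,4E,6E)-1-[(tert-butyldimethylsilyl)oxy]-2,7-dimethyl-8-oxoocta-2,4,6-trien-1-yl}-3-(2-{(1R,4R)-4-[(tert-butyldimethylsilyl)oxy]-2,6,6-trimethylcyclohex-2-en-1-yl}ethyl)furan-2(5H)-one (diastereomer mixture at the two new centres) | CC1=C[C@H](O[Si](C)(C)C(C)(C)C)CC(C)(C)[C@H]1CCC1=CC(OC1=O)C(O[Si](C)(C)C(C)(C)C)/C(C)=C/C=C/C=C(C)/C=O | intermediate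
24 | (2E,4E,6E,8Z)-8-[4-(2-{(1R,4R)-4-[(tert-butyldimethylsilyl)oxy]-2,6,6-trimethylcyclohex-2-en-1-yl}ethyl)-5-oxofuran-2(5H)-ylidene]-2,7-dimethylocta-2,4,6-trienal | CC1=C[C@H](O[Si](C)(C)C(C)(C)C)CC(C)(C)[C@H]1CCC1=C/C(=C/C(C)=C/C=C/C=C(C)/C=O)OC1=O | intermediate
25 | (2E,4E,6E,8Z)-8-(4-{2-[(1R,4R)-4-hydroxy-2,6,6-trimethylcyclohex-2-en-1-yl]ethyl}-5-oxofuran-2(5H)-ylidene)-2,7-dimethylocta-2,4,6-trienal | CC1=C[C@H](O)CC(C)(C)[C@H]1CCC1=C/C(=C/C(C)=C/C=C/C=C(C)/C=O)OC1=O | intermediate
26 | (4R,6R)-4-hydroxy-2,2,6-trimethylcyclohexan-1-one (actinol) | O=C1[C@H](C)C[C@@H](O)CC1(C)C | starting material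
27 | (4R,6R)-2,2,6-trimethyl-4-[(triethylsilyl)oxy]cyclohexan-1-one | O=C1[C@H](C)C[C@@H](O[Si](CC)(CC)CC)CC1(C)C | intermediate
28 | lithium (4R)-2,6,6-trimethyl-4-[(triethylsilyl)oxy]cyclohex-1-en-1-olate | [Li+].[O-]C1=C(C)C[C@@H](O[Si](CC)(CC)CC)CC1(C)C | intermediate
29 | (4R)-2,6,6-trimethyl-4-[(triethylsilyl)oxy]cyclohex-1-en-1-yl trifluoromethanesulfonate | FC(F)(F)S(=O)(=O)OC1=C(C)C[C@@H](O[Si](CC)(CC)CC)CC1(C)C | intermediate
30 | (2E)-3-methylpent-2-en-4-yn-1-ol | OC/C=C(C)/C#C | starting material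
31 | (2E,4E)-3-methyl-5-(tributylstannyl)penta-2,4-dien-1-ol | OC/C=C(C)/C=C/[Sn](CCCC)(CCCC)CCCC | intermediate
32 | (2E,4E)-3-methyl-5-{(4R)-2,6,6-trimethyl-4-[(triethylsilyl)oxy]cyclohex-1-en-1-yl}penta-2,4-dien-1-ol | OC/C=C(C)/C=C/C1=C(C)C[C@@H](O[Si](CC)(CC)CC)CC1(C)C | intermediate
33 | (2E,4E)-5-[(4R)-4-hydroxy-2,6,6-trimethylcyclohex-1-en-1-yl]-3-methylpenta-2,4-dien-1-ol | OC/C=C(C)/C=C/C1=C(C)C[C@@H](O)CC1(C)C | intermediate
34 | {(2E,4E)-5-[(4R)-4-hydroxy-2,6,6-trimethylcyclohex-1-en-1-yl]-3-methylpenta-2,4-dien-1-yl}triphenylphosphonium bromide | [Br-].c1ccc(cc1)[P+](c1ccccc1)(c1ccccc1)C/C=C(C)/C=C/C1=C(C)C[C@@H](O)CC1(C)C | intermediate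
35 | {(2E,4E)-5-[(4R)-4-hydroxy-2,6,6-trimethylcyclohex-1-en-1-yl]-3-methylpenta-2,4-dien-1-ylidene}triphenylphosphorane | c1ccc(cc1)P(c1ccccc1)(c1ccccc1)=C/C=C(C)/C=C/C1=C(C)C[C@@H](O)CC1(C)C | intermediate
36 | 11'Z isomer of the target: (5Z)-3-{2-[(1R,4R)-4-hydroxy-2,6,6-trimethylcyclohex-2-en-1-yl]ethyl}-5-{(2E,4E,6E,8Z,10E,12E)-13-[(4R)-4-hydroxy-2,6,6-trimethylcyclohex-1-en-1-yl]-2,7,11-trimethyltrideca-2,4,6,8,10,12-hexaen-1-ylidene}furan-2(5H)-one | CC1=C[C@H](O)CC(C)(C)[C@H]1CCC1=C/C(=C/C(C)=C/C=C/C=C(C)/C=C\C=C(C)\C=C\C2=C(C)C[C@@H](O)CC2(C)C)OC1=O | intermediate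
37 | CNP0242041.1: (5Z)-3-{2-[(1R,4R)-4-hydroxy-2,6,6-trimethylcyclohex-2-en-1-yl]ethyl}-5-{(2E,4E,6E,8E,10E,12E)-13-[(4R)-4-hydroxy-2,6,6-trimethylcyclohex-1-en-1-yl]-2,7,11-trimethyltrideca-2,4,6,8,10,12-hexaen-1-ylidene}furan-2(5H)-one | CC1=C[C@H](O)CC(C)(C)[C@H]1CCC1=C/C(=C/C(C)=C/C=C/C=C(C)/C=C/C=C(C)/C=C/C2=C(C)C[C@@H](O)CC2(C)C)OC1=O | target

**Step count and risks**
Total steps: 19. Longest linear sequence: 14 steps (steps 1–13 and 19).

Step 4 (riskiest; proposed new method). What may go wrong: the Lewis acid may start cationic oligomerisation of isobutylene, the polar transition state may lose a proton (ene-type product) instead of closing the second bond, or the ligand may discriminate the two pyrone faces poorly. Fallback with known chemistry, setting out from 6 and 7: the uncatalysed cycloaddition is run under high pressure (about 1 GPa, CH2Cl2, room temperature), the established way of adding simple alkenes to 2-pyrone-3-carboxylates with retention of the CO2 bridge. This should give racemic prop-2-en-1-yl 5,8,8-trimethyl-3-oxo-2-oxabicyclo[2.2.2]oct-5-ene-4-carboxylate F1. Deallylation as in step 5 gives racemic 5,8,8-trimethyl-3-oxo-2-oxabicyclo[2.2.2]oct-5-ene-4-carboxylic acid F2, which is resolved by crystallisation of the 1-phenylethan-1-aminium salt of the (1S,4R)-acid F3 (the amine is taken as the enantiomer that makes this salt the less soluble one). Acidification of the salt returns to the route at 9.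

Step 12. What may go wrong: condensation at both ends of the dialdehyde, Lewis-acid-induced isomerisation or decomposition of the trienal, or incomplete and non-selective elimination. Fallback, setting out from 20 and 21: 20 is silylated separately (TBSOTf, Et3N, CH2Cl2) and bis-silyl furan 22 is isolated. Dialdehyde 21 is converted with HC(OMe)3 and catalytic p-TsOH in MeOH into its mono-acetal (2E,4E,6E)-8,8-dimethoxy-2,7-dimethylocta-2,4,6-trienal F4, the unreacted dialdehyde being recycled. Catalytic TMSOTf at −78 °C then activates the acetal in preference to the free conjugated aldehyde, and addition of 22 gives 5-[(2E,4E,6E)-1-methoxy-2,7-dimethyl-8-oxoocta-2,4,6-trien-1-yl]-3-(2-{(1R,4R)-4-[(tert-butyldimethylsilyl)oxy]-2,6,6-trimethylcyclohex-2-en-1-yl}ethyl)furan-2(5H)-one F5. Elimination of methanol with DBU comes back to the route at 24.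

Step 11. What may go wrong: base-induced decomposition of the bromobutenolide may outrun the slow alkyl transmetalation, and the alkylborane may protodeboronate. Fallback, setting out from 17: hydroboration with 9-BBN and oxidation with NaBO3·4H2O gives 2-[(1R,4R)-4-hydroxy-2,6,6-trimethylcyclohex-2-en-1-yl]ethan-1-ol F6. Selective oxidation of the primary alcohol (TEMPO, PhI(OAc)2) gives 2-[(1R,4R)-4-hydroxy-2,6,6-trimethylcyclohex-2-en-1-yl]acetaldehyde F7. Wittig reaction with 3-(triphenylphosphoranylidene)dihydrofuran-2(3H)-one (toluene, 60 °C) gives (3E)-3-{2-[(1R,4R)-4-hydroxy-2,6,6-trimethylcyclohex-2-en-1-yl]ethylidene}oxolan-2-one F8. Shifting the exocyclic double bond into the ring with RhCl3·3H2O (cat.) in EtOH comes back to the route at 20.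

**Further compounds**
F1 | step 4 | racemic prop-2-en-1-yl 5,8,8-trimethyl-3-oxo-2-oxabicyclo[2.2.2]oct-5-ene-4-carboxylate | CC1=CC2CC(C)(C)C1(C(=O)OCC=C)C(=O)O2
F2 | step 4 | racemic 5,8,8-trimethyl-3-oxo-2-oxabicyclo[2.2.2]oct-5-ene-4-carboxylic acid | CC1=CC2CC(C)(C)C1(C(=O)O)C(=O)O2
F3 | step 4 | 1-phenylethan-1-aminium (1S,4R)-5,8,8-trimethyl-3-oxo-2-oxabicyclo[2.2.2]oct-5-ene-4-carboxylate (configuration of the amine not encoded in the SMILES) | CC([NH3+])c1ccccc1.CC1=C[C@@H]2CC(C)(C)[C@@]1(C(=O)[O-])C(=O)O2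
F4 | step 12 | (2E,4E,6E)-8,8-dimethoxy-2,7-dimethylocta-2,4,6-trienal | COC(OC)/C(C)=C/C=C/C=C(C)/C=O
F5 | step 12 | 5-[(2E,4E,6E)-1-methoxy-2,7-dimethyl-8-oxoocta-2,4,6-trien-1-yl]-3-(2-{(1R,4R)-4-[(tert-butyldimethylsilyl)oxy]-2,6,6-trimethylcyclohex-2-en-1-yl}ethyl)furan-2(5H)-one | CC1=C[C@H](O[Si](C)(C)C(C)(C)C)CC(C)(C)[C@H]1CCC1=CC(OC1=O)C(OC)/C(C)=C/C=C/C=C(C)/C=O
F6 | step 11 | 2-[(1R,4R)-4-hydroxy-2,6,6-trimethylcyclohex-2-en-1-yl]ethan-1-ol | CC1=C[C@H](O)CC(C)(C)[C@H]1CCO
F7 | step 11 | 2-[(1R,4R)-4-hydroxy-2,6,6-trimethylcyclohex-2-en-1-yl]acetaldehyde | CC1=C[C@H](O)CC(C)(C)[C@H]1CC=O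
F8 | step 11 | (3E)-3-{2-[(1R,4R)-4-hydroxy-2,6,6-trimethylcyclohex-2-en-1-yl]ethylidene}oxolan-2-one | CC1=C[C@H](O)CC(C)(C)[C@H]1C/C=C1\CCOC1=O
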